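**Retrosynthetic overview**
- Locants: C1 = CHOBz next to the quaternary carbon, C2=C3, C4 = CHOBz, C5 = CHOH, C6 = C(OH), C7 = CH2OH. The plan rests on the ring fragment C7–C6–C1–C2=C3: with C7 raised to CO2H it is a γ,δ-unsaturated acid whose α-carbon C6 is bonded to C1, the allylic neighbour of the ring alkene.
- Target 24 ⇐ benzoylation of O1/O4 after oxidative removal of arylmethyl ethers ⇐ reduction of CO2H to C7H2OH ⇐ cyclohexenecarboxylic acid 18.
- 18 ⇐ C6–C1 disconnection: Ireland–Claisen [3,3] shift of the silyl ketene acetal of δ-lactone 15 (C7 carbonyl, ring oxygen on C3, a (Z)-2-(4-methoxybenzyloxy)vinyl group C2=C1 on C3).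
- 15 ⇐ vinyl lactone 11 by Z-selective enol-ether cross-metathesis ⇐ D-glucuronic acid (C2–C7 = sugar C1–C6, C3 = sugar C2; O3 and O5 carried as naphthylmethyl ethers).
- Ring order: the δ-lactone is closed first (step 6) and is traded for the carbocycle in step 10, the only carbocycle-forming step.

Key step: step 10

Remark: D-glucuronic acid is entered as its catalogue 1,2-O-isopropylidene 6,3-lactone 1 (otherwise one acetonation of D-glucuronolactone); NAP = naphthalen-2-ylmethyl, PMB = 4-methoxybenzyl, TES = triethylsilyl, TBS = tert-butyldimethylsilyl, and the C1–C7 locants above are used for all compounds from 10 on.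

**Step 1**
Reactants: 1 1,2-O-isopropylidene-α-D-glucofuranurono-6,3-lactone
Product: 2 methyl 1,2-O-isopropylidene-α-D-glucofuranuronate
Conditions: MeOH, Et3N (0.2 equiv), rt
Reagents that add atoms: methanol, CO
Why: Base-catalysed alcoholysis (transesterification) of the strained cis-fused γ-lactone should open it to the methyl ester and free O3–H and O5–H without touching a stereocentre.

**Step 2**
Reactants: 3 naphthalen-2-ylmethanol; 4 trichloroacetonitrile
Product: 5 naphthalen-2-ylmethyl 2,2,2-trichloroacetimidate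
Conditions: DBU (0.1 equiv), CH2Cl2, 0 °C
Reagents that add atoms: none
Why: Base-catalysed addition of the alcohol to the nitrile (imidate formation) is the standard entry to acid-activated arylmethylating agents.

**Step 3**
Reactants: 2 methyl 1,2-O-isopropylidene-α-D-glucofuranuronate; 5 naphthalen-2-ylmethyl 2,2,2-trichloroacetimidate (3 equiv)
Product: 6 methyl 1,2-O-isopropylidene-3,5-di-O-(naphthalen-2-ylmethyl)-α-D-glucofuranuronate
Conditions: TfOH (0.1 equiv), CH2Cl2/cyclohexane (1:2), 0 °C → rt
Reagents that add atoms: none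
Why: Acid-catalysed imidate O-alkylation etherifies both the hindered O3–H and the α-hydroxy-ester O5–H without base, so the ester is neither eliminated nor cleaved; NAP is used instead of PMB because it withstands the aqueous acid of step 4 and still leaves with DDQ.

**Step 4**
Reactants: 6 methyl 1,2-O-isopropylidene-3,5-di-O-(naphthalen-2-ylmethyl)-α-D-glucofuranuronate
Product: 8 3,5-di-O-(naphthalen-2-ylmethyl)-D-glucofuranuronic acid (lactol; anomer mixture), via lithium uronate 7 (not isolated)
Conditions: LiOH·H2O (2 equiv), THF/H2O (3:1), 0 °C; then TFA/H2O (4:1), 0 °C → rt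
Reagents that add atoms: lithium hydroxide, [Li+].[OH-]
Why: Saponification followed by acid hydrolysis of the 1,2-O-isopropylidene acetal frees the carboxylic acid, the C1 lactol and O2–H, while the NAP ethers should resist aqueous TFA.

**Step 5**
Reactants: 8 3,5-di-O-(naphthalen-2-ylmethyl)-D-glucofuranuronic acid
Product: 9 6,7-dideoxy-2,4-di-O-(naphthalen-2-ylmethyl)-L-gulo-hept-6-enonic acid
Conditions: Ph3PCH3Br (5 equiv), KOtBu (5 equiv), THF, 0 °C → rt; aq. HCl to pH 3
Reagents that add atoms: methyltriphenylphosphonium bromide, C[P+](c1ccccc1)(c1ccccc1)c1ccccc1.[Br-]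
Why: Wittig methylenation of the lactol through its open hydroxy-aldehyde form; the carboxylate and the alkoxide next to the aldehyde, formed first, shield the chain from enolisation, β-elimination and retro-aldol cleavage, so the sugar C2 stereocentre (the later C3) is kept.

**Step 6**
Reactants: 9 6,7-dideoxy-2,4-di-O-(naphthalen-2-ylmethyl)-L-gulo-hept-6-enonic acid
Product: 10 6,7-dideoxy-2,4-di-O-(naphthalen-2-ylmethyl)-L-gulo-hept-6-enono-1,5-lactone (δ-lactone: C7 carbonyl; ring O on C3; vinyl on C3; C4-ONAP; C5-OH; C6-ONAP)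
Conditions: TsOH·H2O (5 mol %), toluene, 4 Å MS, 70 °C
Reagents that add atoms: none
Why: Acid-catalysed lactonisation can only close the six-membered ring onto the allylic hydroxyl (the other free hydroxyl would give a β-lactone), and as an acyl–oxygen esterification it keeps the C3 configuration.

**Step 7**
Reactants: 10 vinyl δ-lactone with free C5-OH
Product: 11 6,7-dideoxy-2,4-di-O-(naphthalen-2-ylmethyl)-3-O-triethylsilyl-L-gulo-hept-6-enono-1,5-lactone (C5-OTES)
Conditions: TESOTf (1.3 equiv), 2,6-lutidine (2.5 equiv), CH2Cl2, −78 → 0 °C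
Reagents that add atoms: triethylsilyl trifluoromethanesulfonate, CC[Si](CC)(CC)OS(=O)(=O)C(F)(F)F
Why: Silyl triflate with a hindered pyridine base silylates the flanked secondary hydroxyl without opening the lactone; the silyl ether is a poor leaving group for the enolate chemistry of step 10 and is removed under mild acid fluoride at the end.

**Step 8**
Reactants: 12 4-methoxybenzyl alcohol; 13 vinyl acetate (2 equiv)
Product: 14 4-methoxybenzyl vinyl ether
Conditions: [Ir(cod)Cl]2 (1 mol %), Na2CO3 (0.6 equiv), toluene, 100 °C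
Reagents that add atoms: none
Why: Iridium-catalysed transfer vinylation of a primary alcohol with vinyl acetate gives the vinyl ether directly, the carbonate taking up the acetic acid.

**Step 9**
Reactants: 11 vinyl δ-lactone (C5-OTES); 14 4-methoxybenzyl vinyl ether (10 equiv)
Product: 15 (6Z)-6-deoxy-7-O-(4-methoxybenzyl)-2,4-di-O-(naphthalen-2-ylmethyl)-3-O-triethylsilyl-L-gulo-hept-6-enono-1,5-lactone (δ-lactone with a (Z)-CH=CH-OPMB group on C3)
Conditions: Mo(N-1-adamantyl)(CHCMe2Ph)(2,5-dimethylpyrrolide)(OAr) (5 mol %; OAr = 3,3'-dibromo-2'-(tert-butyldimethylsilyloxy)-5,5',6,6',7,7',8,8'-octahydro-1,1'-binaphth-2-olate), benzene, 22 °C, reduced pressure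
Reagents that add atoms: none
Why: Catalyst-controlled Z-selective cross-metathesis of a terminal alkene with an enol ether: the small imido and large aryloxide ligands of the molybdenum monoaryloxide pyrrolide alkylidene force an all-cis metallacyclobutane that should release the (Z)-enol ether, and excess 14 with removal of ethylene drives the exchange.

**Step 10**
Reactants: 15 δ-lactone with the (Z)-2-(4-methoxybenzyloxy)vinyl group on C3
Product: 18 cyclohex-2-ene-6-carboxylic acid (C1-OPMB; C4-ONAP; C5-OTES; C6-ONAP; C7 = CO2H; ring configuration as in 24), via silyl ketene acetal 16 (not isolated), via trimethylsilyl ester 17 (not isolated)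
Conditions: TMSCl/Et3N (1:1, 8 equiv), THF, −78 °C; LDA (1.6 equiv), −78 °C, 30 min; → rt; toluene, 95 °C; then 1 M aq. citric acid, THF, 0 °C
Reagents that add atoms: none
Why: LDA in the presence of TMSCl/Et3N removes C6–H and the lithium enolate is O-silylated as it forms, giving the endocyclic ketene acetal 16 (C6=C7) before the C5 silyloxy group can be expelled; on warming, 16 undergoes the Ireland–Claisen [3,3] shift through the array C6=C7–O–C3–C2=C1, which makes C6–C1 and C2=C3 and breaks C3–O, and aqueous work-up hydrolyses silyl ester 17. The closest known reactions are the Claisen rearrangement of lactone silyl ketene acetals that carry an alkenyl group on the carbinol carbon (lactone to cycloalkenecarboxylic acid) and the ester-enolate Claisen rearrangement of 3-O-acyl glycals, which share the enol-ether allyl terminus. The cyclohexene ring is closed pericyclically, by suprafacial C6–C1 bonding across a boat-shaped six-centre transition state with the outline of a bicyclo[2.2.2]octene (bridgeheads C3 and C6); a chair is excluded because C3 and C6 are tied by the C4–C5 bridge and C2=C3 must become a cis ring alkene. C6 is set by the C3 stereocentre (C2 of D-glucuronic acid): the vinyl group reaches only the lactone face it stands on, so C7 ends on the face from which the ring oxygen departs and the C6 oxygen trans to the C5 oxygen. C1 is set by the (Z) geometry of the enol ether, which in this boat puts the C1 oxygen on the side of the C4–C5 bridge, cis to the C6 oxygen. The step needs O-silylation to outrun β-elimination (secured by the internal TMSCl quench at −78 °C) and rearrangement to outrun ionisation of the allylic C3–O bond (secured by the neutral, amine-buffered, aprotic medium).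

**Step 11**
Reactants: 18 cyclohex-2-ene-6-carboxylic acid
Product: 19 primary alcohol (C1-OPMB; C4-ONAP; C5-OTES; C6-ONAP; C7H2OH)
Conditions: LiAlH4 (3 equiv), THF, 0 → 40 °C; Rochelle salt work-up
Reagents that add atoms: none
Why: Hydride reduction of the hindered α-alkoxy acid to the neopentyl-type alcohol; ethers, silyl ether and the isolated ring alkene are inert to LiAlH4.

**Step 12**
Reactants: 19 primary alcohol
Product: 20 C7 silyl ether (C1-OPMB; C4-ONAP; C5-OTES; C6-ONAP; C7-OTBS)
Conditions: TBSCl (1.5 equiv), imidazole (3 equiv), DMF, rt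
Reagents that add atoms: tert-butyldimethylsilyl chloride, CC(C)(C)[Si](C)(C)Cl
Why: Standard silylation masks the primary hydroxyl, which would otherwise be the first to be benzoylated in step 14.

**Step 13**
Reactants: 20 fully protected cyclohexene
Product: 21 triol (C1-OH; C4-OH; C6-OH; C5-OTES; C7-OTBS)
Conditions: DDQ (4 equiv), CH2Cl2/pH 7 phosphate buffer (10:1), 0 °C → rt
Reagents that add atoms: none
Why: Oxidative cleavage of electron-rich arylmethyl ethers (benzylic hydride abstraction by DDQ, then hydrolysis of the oxocarbenium ion) removes the PMB and both NAP groups, while silyl ethers and the alkene are spared in the buffered two-phase medium.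

**Step 14**
Reactants: 21 triol; 22 benzoyl chloride (2.6 equiv)
Product: 23 1,4-dibenzoate (C1-OBz; C4-OBz; C6-OH; C5-OTES; C7-OTBS)
Conditions: pyridine, DMAP (0.1 equiv), CH2Cl2, 0 °C → rt
Reagents that add atoms: none
Why: Acylation with an acid chloride takes the two secondary allylic hydroxyls and leaves the tertiary C6 hydroxyl, which is too hindered to react under these conditions.

**Step 15**
Reactants: 23 1,4-dibenzoate
Product: 24 (1S,4R,5S,6R)-5,6-dihydroxy-6-(hydroxymethyl)cyclohex-2-ene-1,4-diyl dibenzoate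
Conditions: HF·pyridine, pyridine, THF, 0 °C → rt
Reagents that add atoms: none
Why: Weakly acidic fluoride cleaves the secondary TES and primary TBS ethers; basic fluoride is avoided so that the benzoates should not migrate to the freed O5 and O7 hydroxyls.

**Compound list**
1 | 1,2-O-isopropylidene-α-D-glucofuranurono-6,3-lactone | CC1(C)O[C@H]2O[C@@H]3[C@H](O)C(=O)O[C@@H]3[C@H]2O1 | starting material
2 | methyl 1,2-O-isopropylidene-α-D-glucofuranuronate | CC1(C)O[C@H]2O[C@H]([C@H](O)C(=O)OC)[C@H](O)[C@H]2O1 | intermediate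
3 | naphthalen-2-ylmethanol | OCc1ccc2ccccc2c1 | starting material
4 | trichloroacetonitrile | N#CC(Cl)(Cl)Cl | starting material
5 | naphthalen-2-ylmethyl 2,2,2-trichloroacetimidate | N=C(OCc1ccc2ccccc2c1)C(Cl)(Cl)Cl | intermediate
6 | methyl 1,2-O-isopropylidene-3,5-di-O-(naphthalen-2-ylmethyl)-α-D-glucofuranuronate | CC1(C)O[C@H]2O[C@H]([C@H](OCc3ccc4ccccc4c3)C(=O)OC)[C@H](OCc3ccc4ccccc4c3)[C@H]2O1 | intermediate
7 | lithium 1,2-O-isopropylidene-3,5-di-O-(naphthalen-2-ylmethyl)-α-D-glucofuranuronate | CC1(C)O[C@H]2O[C@H]([C@H](OCc3ccc4ccccc4c3)C(=O)[O-])[C@H](OCc3ccc4ccccc4c3)[C@H]2O1.[Li+] | intermediate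
8 | 3,5-di-O-(naphthalen-2-ylmethyl)-D-glucofuranuronic acid (lactol, anomer mixture) | OC1O[C@H]([C@H](OCc2ccc3ccccc3c2)C(=O)O)[C@H](OCc2ccc3ccccc3c2)[C@H]1O | intermediate
9 | 6,7-dideoxy-2,4-di-O-(naphthalen-2-ylmethyl)-L-gulo-hept-6-enonic acid | C=C[C@H](O)[C@@H](OCc1ccc2ccccc2c1)[C@H](O)[C@H](OCc1ccc2ccccc2c1)C(=O)O | intermediate
10 | 6,7-dideoxy-2,4-di-O-(naphthalen-2-ylmethyl)-L-gulo-hept-6-enono-1,5-lactone | O=C1O[C@@H](C=C)[C@@H](OCc2ccc3ccccc3c2)[C@H](O)[C@@H]1OCc1ccc2ccccc2c1 | intermediate
11 | 6,7-dideoxy-2,4-di-O-(naphthalen-2-ylmethyl)-3-O-triethylsilyl-L-gulo-hept-6-enono-1,5-lactone | O=C1O[C@@H](C=C)[C@@H](OCc2ccc3ccccc3c2)[C@H](O[Si](CC)(CC)CC)[C@@H]1OCc1ccc2ccccc2c1 | intermediate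
12 | 4-methoxybenzyl alcohol | COc1ccc(CO)cc1 | starting material
13 | vinyl acetate | C=COC(C)=O | starting material
14 | 4-methoxybenzyl vinyl ether | C=COCc1ccc(OC)cc1 | intermediate
15 | (6Z)-6-deoxy-7-O-(4-methoxybenzyl)-2,4-di-O-(naphthalen-2-ylmethyl)-3-O-triethylsilyl-L-gulo-hept-6-enono-1,5-lactone | O=C1O[C@@H](/C=C\OCc2ccc(OC)cc2)[C@@H](OCc2ccc3ccccc3c2)[C@H](O[Si](CC)(CC)CC)[C@@H]1OCc1ccc2ccccc2c1 | intermediate
16 | trimethylsilyl ketene acetal of 15 (C6=C7, OTMS on C7) | C[Si](C)(C)OC1=C(OCc2ccc3ccccc3c2)[C@@H](O[Si](CC)(CC)CC)[C@H](OCc2ccc3ccccc3c2)[C@H](/C=C\OCc2ccc(OC)cc2)O1 | intermediate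
17 | trimethylsilyl ester of acid 18 | COc1ccc(CO[C@H]2C=C[C@@H](OCc3ccc4ccccc4c3)[C@H](O[Si](CC)(CC)CC)[C@]2(OCc2ccc3ccccc3c2)C(=O)O[Si](C)(C)C)cc1 | intermediate
18 | cyclohex-2-ene-6-carboxylic acid with C1-OPMB, C4-ONAP, C5-OTES, C6-ONAP (O1, O4, O6 on one ring face; O5 and CO2H on the other) | COc1ccc(CO[C@H]2C=C[C@@H](OCc3ccc4ccccc4c3)[C@H](O[Si](CC)(CC)CC)[C@]2(OCc2ccc3ccccc3c2)C(=O)O)cc1 | intermediate
19 | C7 primary alcohol from 18 (same ring substituents and configuration) | COc1ccc(CO[C@H]2C=C[C@@H](OCc3ccc4ccccc4c3)[C@H](O[Si](CC)(CC)CC)[C@]2(OCc2ccc3ccccc3c2)CO)cc1 | intermediate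
20 | C7 tert-butyldimethylsilyl ether of 19 | COc1ccc(CO[C@H]2C=C[C@@H](OCc3ccc4ccccc4c3)[C@H](O[Si](CC)(CC)CC)[C@]2(OCc2ccc3ccccc3c2)CO[Si](C)(C)C(C)(C)C)cc1 | intermediate
21 | triol with C1-OH, C4-OH, C6-OH, C5-OTES, C7-OTBS | O[C@H]1C=C[C@@H](O)[C@H](O[Si](CC)(CC)CC)[C@]1(O)CO[Si](C)(C)C(C)(C)C | intermediate
22 | benzoyl chloride | O=C(Cl)c1ccccc1 | starting material
23 | 1,4-dibenzoate with C6-OH, C5-OTES, C7-OTBS | O=C(O[C@H]1C=C[C@@H](OC(=O)c2ccccc2)[C@H](O[Si](CC)(CC)CC)[C@]1(O)CO[Si](C)(C)C(C)(C)C)c1ccccc1 | intermediate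
24 | (1S,4R,5S,6R)-5,6-dihydroxy-6-(hydroxymethyl)cyclohex-2-ene-1,4-diyl dibenzoate | O=C(O[C@H]1C=C[C@@H](OC(=O)c2ccccc2)[C@H](O)[C@]1(O)CO)c1ccccc1 | target

**Step count**
Total: 15 steps. Longest linear sequence: 13 steps (1 → 24 through steps 1, 3, 4, 5, 6, 7, 9, 10, 11, 12, 13, 14, 15).

**Steps most likely to fail**

1. Step 10 (key step). The lithium enolate may expel the C5 silyloxy group (β-elimination) before it is silylated, or the ketene acetal may decompose before it reaches the strained boat. The fallback sets out from 15 and changes what the β-oxygen is while the enolate exists. Buffered desilylation (TBAF/AcOH, THF, 0 °C) gives the C5-hydroxy lactone F1. Two equivalents of LDA (THF, −78 °C) then make the C5 alkoxide and the enolate, so the β-oxygen is an oxido group that cannot leave; this is the dianionic ester-enolate Claisen variant known for allyl β-hydroxy esters. TMSCl, warming to 60–80 °C and acidic work-up give the hydroxy acid F2. TESOTf/2,6-lutidine, followed by K2CO3 in aqueous MeOH to cleave only the silyl ester, comes back to the route at 18.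

2. Step 9. Metathesis may be sluggish at the branched, oxygen-flanked terminal alkene, and secondary metathesis may erode the Z geometry. The fallback sets out from lactol acid 8 and builds the enol ether by C–O coupling on a geometrically defined vinyl iodide. Stork–Zhao olefination ((iodomethyl)triphenylphosphonium iodide, NaHMDS, THF/DMPU, −78 °C → rt) should give the (Z)-iodoalkene hydroxy acid F3. Lactonisation as in step 6 gives the iodovinyl lactone F4, and TESOTf/2,6-lutidine gives its C5 silyl ether F5. CuI/3,4,7,8-tetramethyl-1,10-phenanthroline-catalysed coupling of F5 with 4-methoxybenzyl alcohol 12 (Cs2CO3, toluene, 80 °C), which keeps the alkene geometry, comes back to the route at 15.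

3. Step 13. While the slower NAP ethers are still being cleaved, the C6 oxocarbenium ion may be trapped by the freshly freed cis C1 hydroxyl as a naphthylidene acetal, and the liberated allylic alcohols may be over-oxidised. The fallback sets out from 20 and stages the deprotection. DDQ (1.1 equiv, CH2Cl2/pH 7 buffer, 0 °C) cleaves only the faster PMB ether and gives the C1 alcohol F6. Benzoylation with 22 in pyridine gives the monobenzoate F7. DDQ (3 equiv, rt) then removes both NAP ethers with no free hydroxyl beside C6, giving the C4,C6-diol F8. Benzoylation of the secondary O4 with 22 comes back to the route at 23.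

**Further compounds**
F1 | step 10 | C5-hydroxy δ-lactone with the (Z)-2-(4-methoxybenzyloxy)vinyl group on C3 (15 without the silyl group) | O=C1O[C@@H](/C=C\OCc2ccc(OC)cc2)[C@@H](OCc2ccc3ccccc3c2)[C@H](O)[C@@H]1OCc1ccc2ccccc2c1
F2 | step 10 | C5-hydroxy cyclohex-2-ene-6-carboxylic acid (18 without the silyl group) | COc1ccc(CO[C@H]2C=C[C@@H](OCc3ccc4ccccc4c3)[C@H](O)[C@]2(OCc2ccc3ccccc3c2)C(=O)O)cc1
F3 | step 9 | (6Z)-6,7-dideoxy-7-iodo-2,4-di-O-(naphthalen-2-ylmethyl)-L-gulo-hept-6-enonic acid | I/C=C\[C@H](O)[C@@H](OCc1ccc2ccccc2c1)[C@H](O)[C@H](OCc1ccc2ccccc2c1)C(=O)O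
F4 | step 9 | (6Z)-6,7-dideoxy-7-iodo-2,4-di-O-(naphthalen-2-ylmethyl)-L-gulo-hept-6-enono-1,5-lactone | O=C1O[C@@H](/C=C\I)[C@@H](OCc2ccc3ccccc3c2)[C@H](O)[C@@H]1OCc1ccc2ccccc2c1
F5 | step 9 | 3-O-triethylsilyl ether of F4 | O=C1O[C@@H](/C=C\I)[C@@H](OCc2ccc3ccccc3c2)[C@H](O[Si](CC)(CC)CC)[C@@H]1OCc1ccc2ccccc2c1
F6 | step 13 | C1 alcohol with C4-ONAP, C6-ONAP, C5-OTES, C7-OTBS | O[C@H]1C=C[C@@H](OCc2ccc3ccccc3c2)[C@H](O[Si](CC)(CC)CC)[C@]1(OCc1ccc2ccccc2c1)CO[Si](C)(C)C(C)(C)C
F7 | step 13 | C1 benzoate of F6 | O=C(O[C@H]1C=C[C@@H](OCc2ccc3ccccc3c2)[C@H](O[Si](CC)(CC)CC)[C@]1(OCc1ccc2ccccc2c1)CO[Si](C)(C)C(C)(C)C)c1ccccc1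
F8 | step 13 | C1 benzoate with C4-OH, C6-OH, C5-OTES, C7-OTBS | O=C(O[C@H]1C=C[C@@H](O)[C@H](O[Si](CC)(CC)CC)[C@]1(O)CO[Si](C)(C)C(C)(C)C)c1ccccc1
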